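## Retrosynthetic overview

1. Michaolide F comes from TES removal and sulfoxide-elimination α-methylenation of a 14-membered macrocycle. The bold key step closes that ring last, by Ni(0)-mediated head-to-head coupling of the C9–Br and C10–Br allylic bromides. Both E-trisubstituted alkenes, the epoxide, the acetate and the trans-lactone are carried in unchanged.
2. The bis-bromide comes from a Zn-Barbier allylation of the C14 aldehyde with a 3-(bromomethyl)butenolide. This gives the trans-fused lactone, and C14 is then inverted by Mitsunobu.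
3. The butenolide is formed by RCM of an acrylate ester of a bis-allylic alcohol. C5 is set by CBS reduction and C2 by Sharpless kinetic resolution. The trans-epoxide is set by Sharpless AE on the C5 allylic alcohol.
4. Ring order: lactone (RCM, step 13), then epoxide (step 15), then 14-membered carbocycle (Ni, step 29), then α-methylene (step 31).

Assumptions, one line each:
- L-(+)-DET is the matched tartrate for the (R)-C5 allylic alcohol (Sharpless model). The enantiomer of DET with which the (S)-C2 carbinol is slow-reacting is used in step 9.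
- The C15 epimers of the thiophenol adducts are interchangeable, because both give the same alkene on sulfoxide elimination.
- Aldehydes 5 and 26 are β,γ-unsaturated and are used crude and immediately.

## Route

**Step 1**
Reactants: 1 (methallyl alcohol)
Product: 2 (methallyl 4-methoxybenzyl ether)
Conditions: NaH, PMBCl, TBAI (cat.), THF/DMF, 0 °C→rt
Reagents that add atoms: PMBCl, COc1ccc(CCl)cc1
Why: Williamson etherification gives a PMB group that is removable under neutral oxidative conditions at the end of the sequence.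

**Step 2**
Reactants: 3 (but-3-en-1-ol, 3 equiv), 2
Product: 4 ((3E)-5-[(4-methoxybenzyl)oxy]-4-methylpent-3-en-1-ol)
Conditions: Hoveyda–Grubbs II (5 mol%), CH2Cl2, 40 °C; separate E/Z (about 4:1)
Reagents that add atoms: none (ethylene is lost)
Why: Cross-metathesis of a terminal alkene with a 1,1-disubstituted alkene gives the trisubstituted E-alkene. This is the C6–C9 isoprenoid unit with the correct E geometry for C7=C8.

**Step 3**
Reactants: 4
Product: 5 ((3E)-5-PMBO-4-methylpent-3-enal)
Conditions: Dess–Martin periodinane, NaHCO3, CH2Cl2, 0 °C; use crude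
Reagents that add atoms: none
Why: Mild oxidation of the primary alcohol avoids isomerisation of the β,γ-alkene into conjugation.

**Step 4**
Reactants: 5
Product: 6 (racemic 7-PMBO-2,6-dimethylhepta-1,5-dien-3-ol)
Conditions: isopropenylMgBr, THF, –78 °C
Reagents that add atoms: isopropenylmagnesium bromide, C=C(C)[Mg]Br
Why: Grignard 1,2-addition forms the C4–C5 bond; C5 is racemic here and is set in steps 5–6 by oxidation and CBS reduction.

**Step 5**
Reactants: 6
Product: 7 (enone)
Conditions: MnO2 (10 equiv), CH2Cl2, rt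
Reagents that add atoms: none
Why: MnO2 oxidises allylic alcohols chemoselectively, which removes the racemic C5 stereocentre.

**Step 6**
Reactants: 7
Product: 8 ((3R,5E)-7-PMBO-2,6-dimethylhepta-1,5-dien-3-ol; this is C5 (R))
Conditions: (S)-Me-CBS (10 mol%), BH3·SMe2, THF, –20 °C
Reagents that add atoms: none (hydride only)
Why: In the Corey–Bakshi–Shibata reduction the planar isopropenyl group acts as the large group, so (S)-catalyst gives the (R)-alcohol; this sets C5.

**Step 7**
Reactants: 8
Product: 9 (C5-OTBS ether)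
Conditions: TBSOTf, 2,6-lutidine, CH2Cl2, –78→0 °C
Reagents that add atoms: TBSOTf, CC(C)(C)[Si](C)(C)OS(=O)(=O)C(F)(F)F
Why: Masking C5-OH prevents hydroxyl-directed epoxidation during the kinetic resolution in step 9; the stereocentre is untouched.

**Step 8**
Reactants: 9 (1 equiv), penta-1,4-dien-3-ol (5 equiv, reagent)
Product: 10 (C3=C4 E-bis-allylic alcohol, mixture of C2 epimers)
Conditions: Hoveyda–Grubbs II (5 mol%), CH2Cl2, 40 °C
Reagents that add atoms: penta-1,4-dien-3-ol, C=CC(O)C=C
Why: Cross-metathesis with one vinyl group of divinylcarbinol builds the E-trisubstituted C3=C4 alkene and leaves the vinyl group needed for RCM; C2 is formed as a 1:1 epimer mixture.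

**Step 9**
Reactants: 10
Product: 11 ((3S,4E,6R,8E)-6-TBSO-10-PMBO-5,9-dimethyldeca-1,4,8-trien-3-ol; C2 (S), C5 (R))
Conditions: Ti(OiPr)4, DET (whichever enantiomer leaves the (S)-C2 epimer unreacted), TBHP (0.6 equiv), 3 Å MS, CH2Cl2, –20 °C
Reagents that add atoms: none (TBHP is consumed by the discarded fast epimer)
Why: In Sharpless kinetic resolution the (R)-C2 epimer epoxidises fast with the chosen DET enantiomer and is discarded, while the slow (S)-epimer is recovered; this sets C2.

**Step 10**
Reactants: 12 (ethyl 2-(hydroxymethyl)acrylate)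
Product: 13 (TBDPS ether)
Conditions: TBDPSCl, imidazole, DMF, rt
Reagents that add atoms: TBDPSCl, CC(C)(C)[Si](Cl)(c1ccccc1)c1ccccc1
Why: Silylation installs a protected C17 handle on the acrylate.

**Step 11**
Reactants: 13
Product: 14 (2-[(TBDPSO)methyl]acrylic acid)
Conditions: LiOH, THF/H2O, 0 °C
Reagents that add atoms: hydroxide, [Li+].[OH-] (oxygen retained as CO2H)
Why: Ester saponification gives the acid for the Yamaguchi esterification; the TBDPS ether survives.

**Step 12**
Reactants: 11, 14
Product: 15 (acrylate ester, C2 retained as (S))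
Conditions: 2,4,6-Cl3C6H2COCl, Et3N, THF; then DMAP, toluene, rt
Reagents that add atoms: none
Why: Yamaguchi esterification goes through a mixed anhydride, with no change at the carbinol carbon.

**Step 13**
Reactants: 15
Product: 16 ((5R)-3-[(TBDPSO)methyl]-5-[side chain]furan-2(5H)-one; the trisubstituted C3=C4 alkene is untouched)
Conditions: Hoveyda–Grubbs II (5 mol%), 1,4-benzoquinone (10 mol%), CH2Cl2 (5 mM), 40 °C
Reagents that add atoms: none (ethylene is lost)
Why: Ring-closing metathesis of the vinyl group with the 1,1-disubstituted acrylate forms the butenolide (C1=C15); the stereocentre is unaffected, and this step is the lactone ring-forming step.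

**Step 14**
Reactants: 16
Product: 17 (free C5-OH)
Conditions: HF·pyridine, pyridine, THF, 0 °C→rt
Reagents that add atoms: none
Why: The secondary TBS ether is cleaved selectively, while the primary TBDPS ether and the PMB ether survive.

**Step 15**
Reactants: 17
Product: 18 (trans-epoxy alcohol with C3 (S), C4 (S); C2 is now labelled (S) and C5 (R))
Conditions: Ti(OiPr)4 (1 equiv), L-(+)-DET (1.2 equiv), TBHP, 3 Å MS, CH2Cl2, –20 °C
Reagents that add atoms: tert-butyl hydroperoxide, CC(C)(C)OO (oxygen atom transferred)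
Why: Sharpless AE directed by the (R)-C5 alcohol (matched with L-(+)-DET) epoxidises only the allylic C3=C4 alkene, on the face that gives the (3S,4S) trans-epoxide; this sets C3 and C4.

**Step 16**
Reactants: 18
Product: 19 (C5-OAc)
Conditions: Ac2O, pyridine, DMAP, CH2Cl2, rt
Reagents that add atoms: acetic anhydride, CC(=O)OC(C)=O
Why: Acetylation installs the C5 acetate of the target with retention.

**Step 17**
Reactants: 19
Product: 20 (3-(hydroxymethyl)butenolide)
Conditions: TBAF, AcOH (1:1), THF, 0 °C
Reagents that add atoms: none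
Why: AcOH-buffered fluoride removes the primary allylic TBDPS ether and spares the acetate and epoxide.

**Step 18**
Reactants: 20
Product: 21 (3-(bromomethyl)butenolide, the allyl bromide partner)
Conditions: PPh3, CBr4, CH2Cl2, 0 °C; use crude
Reagents that add atoms: tetrabromomethane, BrC(Br)(Br)Br
Why: Appel bromination of the allylic alcohol under neutral conditions leaves the epoxide intact.

**Step 19**
Reactants: 22 (allyl alcohol)
Product: 23 (allyl PMB ether)
Conditions: NaH, PMBCl, TBAI (cat.), THF/DMF, 0 °C→rt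
Reagents that add atoms: PMBCl, COc1ccc(CCl)cc1
Why: Williamson etherification.

**Step 20**
Reactants: 24 (isoprenol, 3-methylbut-3-en-1-ol), 23
Product: 25 ((3E)-5-PMBO-3-methylpent-3-en-1-ol, the C10–C14 isoprenoid unit)
Conditions: Hoveyda–Grubbs II (5 mol%), CH2Cl2, 40 °C; separate E/Z
Reagents that add atoms: none (ethylene is lost)
Why: Cross-metathesis gives the E-trisubstituted C11=C12 alkene with the methyl on C12 next to C13.

**Step 21**
Reactants: 25
Product: 26 ((3E)-5-PMBO-3-methylpent-3-enal, the C14 aldehyde)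
Conditions: Dess–Martin periodinane, NaHCO3, CH2Cl2, 0 °C; use crude
Reagents that add atoms: none
Why: Mild oxidation of the primary alcohol to the aldehyde.

**Step 22**
Reactants: 21, 26 (1.5 equiv)
Product: 27 (trans-fused α-methylene lactone with the 14-epi homoallylic alcohol)
Conditions: Zn dust, THF/sat. aq. NH4Cl (1:1), rt
Reagents that add atoms: none
Why: The allylzinc from the butenolide attacks through its γ-carbon (C1) in a chair transition state; C1 is attacked anti to the C2 side chain, giving the trans-lactone; the fixed E-allyl geometry gives the anti adduct, which is the C14 epimer (syn is required), corrected in step 24.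

**Step 23**
Reactants: 27
Product: 28 (PhSCH2 Michael adduct, mixture of C15 epimers)
Conditions: PhSH (3 equiv), Et3N (0.1 equiv), CH2Cl2, 0 °C→rt
Reagents that add atoms: thiophenol, Sc1ccccc1
Why: Thia-Michael addition masks the α-methylene lactone as a sulfide that is compatible with PPh3 and Ni(0).

**Step 24**
Reactants: 28
Product: 29 (C14 formate with inverted configuration)
Conditions: PPh3, DIAD, HCO2H, THF, 0 °C
Reagents that add atoms: formic acid, O=CO
Why: SN2 displacement with inversion of the oxyphosphonium ion sets C14 (R).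

**Step 25**
Reactants: 29
Product: 30 (C14-OH of the target configuration)
Conditions: K2CO3 (0.2 equiv), MeOH/CH2Cl2, 0 °C, 15 min
Reagents that add atoms: none
Why: The formate ester is about 100 times more labile than the acetate or lactone, so it is cleaved selectively and C14 is unchanged.

**Step 26**
Reactants: 30
Product: 31 (C14-OTES)
Conditions: TESOTf, 2,6-lutidine, CH2Cl2, –78 °C
Reagents that add atoms: TESOTf, CC[Si](CC)(CC)OS(=O)(=O)C(F)(F)F
Why: Protecting C14-OH stops the Appel reagents reacting with it later.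

**Step 27**
Reactants: 31
Product: 32 (C9,C10-diol)
Conditions: DDQ (2.4 equiv), CH2Cl2/pH 7 buffer (10:1), 0 °C
Reagents that add atoms: none
Why: Oxidative PMB cleavage frees both primary allylic alcohols and leaves the silyl ether, acetate, epoxide and E-alkenes.

**Step 28**
Reactants: 32
Product: 33 (C9,C10 bis-allylic bromide)
Conditions: PPh3 (3 equiv), CBr4 (3 equiv), CH2Cl2, 0 °C; use crude at once
Reagents that add atoms: tetrabromomethane, BrC(Br)(Br)Br
Why: Appel bromination occurs selectively at the two primary allylic alcohols without allylic transposition.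

**Step 29**
Reactants: 33
Product: 34 (masked macrocycle)
Conditions: Ni(cod)2 (3 equiv), DMF, 25 °C, slow addition to 2 mM
Reagents that add atoms: none
Why: Proposed new method: oxidative addition of both allylic bromides to Ni(0) gives a bis(π-allyl)nickel that reductively eliminates at the two unhindered primary termini (C9 and C10), closing the 14-membered ring with both E-trisubstituted alkenes retained. The closest known reaction is Corey's Ni(0) bis-allyl halide cyclisation (humulene), extended here to an epoxide, acetate, silyl ether and sulfide-bearing substrate.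

**Step 30**
Reactants: 34
Product: 35 (sulfoxides)
Conditions: NaIO4, MeOH/H2O, 0 °C
Reagents that add atoms: sodium periodate, [Na+].[O-]I(=O)(=O)=O
Why: Periodate oxidises the sulfide chemoselectively and does not touch the alkenes or the epoxide.

**Step 31**
Reactants: 35
Product: 36 (α-methylene lactone, TES-protected)
Conditions: toluene, CaCO3, 100 °C
Reagents that add atoms: none
Why: Syn-elimination of PhSOH towards the acidic C15-H forms the exocyclic C15=C17; the sulfoxide stereochemistry is irrelevant.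

**Step 32**
Reactants: 36
Product: 37 (michaolide F)
Conditions: HF·pyridine, pyridine, THF, 0 °C
Reagents that add atoms: none
Why: Buffered fluoride removes TES and leaves the epoxide, acetate and α-methylene lactone intact.

## Compound list

1 | methallyl alcohol | C=C(C)CO | starting material
2 | methallyl PMB ether | C=C(C)COCc1ccc(OC)cc1 | intermediate
3 | but-3-en-1-ol | C=CCCO | starting material
4 | (3E)-5-PMBO-4-methylpent-3-en-1-ol | OCC/C=C(\C)COCc1ccc(OC)cc1 | intermediate
5 | (3E)-5-PMBO-4-methylpent-3-enal | O=CC/C=C(\C)COCc1ccc(OC)cc1 | intermediate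
6 | (±)-(5E)-7-PMBO-2,6-dimethylhepta-1,5-dien-3-ol | C=C(C)C(O)C/C=C(\C)COCc1ccc(OC)cc1 | intermediate
7 | (5E)-7-PMBO-2,6-dimethylhepta-1,5-dien-3-one | C=C(C)C(=O)C/C=C(\C)COCc1ccc(OC)cc1 | intermediate
8 | (3R,5E)-7-PMBO-2,6-dimethylhepta-1,5-dien-3-ol | C=C(C)[C@H](O)C/C=C(\C)COCc1ccc(OC)cc1 | intermediate
9 | (3R,5E)-3-TBSO-7-PMBO-2,6-dimethylhepta-1,5-diene | C=C(C)[C@H](O[Si](C)(C)C(C)(C)C)C/C=C(\C)COCc1ccc(OC)cc1 | intermediate
10 | (3RS,4E,6R,8E)-6-TBSO-10-PMBO-5,9-dimethyldeca-1,4,8-trien-3-ol | C=CC(O)/C=C(\C)[C@H](O[Si](C)(C)C(C)(C)C)C/C=C(\C)COCc1ccc(OC)cc1 | intermediate (C3 epimer mixture)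
11 | (3S,4E,6R,8E)-6-TBSO-10-PMBO-5,9-dimethyldeca-1,4,8-trien-3-ol | C=C[C@H](O)/C=C(\C)[C@H](O[Si](C)(C)C(C)(C)C)C/C=C(\C)COCc1ccc(OC)cc1 | intermediate
12 | ethyl 2-(hydroxymethyl)acrylate | C=C(CO)C(=O)OCC | starting material
13 | ethyl 2-[(TBDPSO)methyl]acrylate | C=C(CO[Si](c1ccccc1)(c1ccccc1)C(C)(C)C)C(=O)OCC | intermediate
14 | 2-[(TBDPSO)methyl]acrylic acid | C=C(CO[Si](c1ccccc1)(c1ccccc1)C(C)(C)C)C(=O)O | intermediate
15 | acrylate ester of 11 | C=C(CO[Si](c1ccccc1)(c1ccccc1)C(C)(C)C)C(=O)O[C@@H](C=C)/C=C(\C)[C@H](O[Si](C)(C)C(C)(C)C)C/C=C(\C)COCc1ccc(OC)cc1 | intermediate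
16 | butenolide: (5R)-3-[(TBDPSO)methyl]-5-[(1E,3R,5E)-3-TBSO-7-PMBO-2,6-dimethylhepta-1,5-dien-1-yl]furan-2(5H)-one | O=C1O[C@H](/C=C(\C)[C@H](O[Si](C)(C)C(C)(C)C)C/C=C(\C)COCc2ccc(OC)cc2)C=C1CO[Si](c1ccccc1)(c1ccccc1)C(C)(C)C | intermediate
17 | C5-OH butenolide | O=C1O[C@H](/C=C(\C)[C@H](O)C/C=C(\C)COCc2ccc(OC)cc2)C=C1CO[Si](c1ccccc1)(c1ccccc1)C(C)(C)C | intermediate
18 | epoxy alcohol: (5S)-5-{(2S,3S)-3-[(1R,3E)-1-hydroxy-5-PMBO-4-methylpent-3-enyl]-3-methyloxiran-2-yl}-3-[(TBDPSO)methyl]furan-2(5H)-one | O=C1O[C@H]([C@@H]2O[C@@]2(C)[C@H](O)C/C=C(\C)COCc2ccc(OC)cc2)C=C1CO[Si](c1ccccc1)(c1ccccc1)C(C)(C)C | intermediate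
19 | C5-acetate of 18 | O=C1O[C@H]([C@@H]2O[C@@]2(C)[C@H](OC(C)=O)C/C=C(\C)COCc2ccc(OC)cc2)C=C1CO[Si](c1ccccc1)(c1ccccc1)C(C)(C)C | intermediate
20 | 3-(hydroxymethyl)butenolide | O=C1O[C@H]([C@@H]2O[C@@]2(C)[C@H](OC(C)=O)C/C=C(\C)COCc2ccc(OC)cc2)C=C1CO | intermediate
21 | 3-(bromomethyl)butenolide | O=C1O[C@H]([C@@H]2O[C@@]2(C)[C@H](OC(C)=O)C/C=C(\C)COCc2ccc(OC)cc2)C=C1CBr | intermediate
22 | allyl alcohol | C=CCO | starting material
23 | allyl PMB ether | C=CCOCc1ccc(OC)cc1 | intermediate
24 | isoprenol | CC(=C)CCO | starting material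
25 | (3E)-5-PMBO-3-methylpent-3-en-1-ol | OCC/C(C)=C/COCc1ccc(OC)cc1 | intermediate
26 | (3E)-5-PMBO-3-methylpent-3-enal | O=CC/C(C)=C/COCc1ccc(OC)cc1 | intermediate
27 | Barbier adduct (trans-lactone, 14-epi-OH, α-methylene) | C=C1C(=O)O[C@H]([C@@H]2O[C@@]2(C)[C@H](OC(C)=O)C/C=C(\C)COCc2ccc(OC)cc2)[C@H]1[C@@H](O)C/C(C)=C/COCc1ccc(OC)cc1 | intermediate
28 | PhS adduct of 27 (C15 epimer mixture) | c1ccccc1SCC1C(=O)O[C@H]([C@@H]2O[C@@]2(C)[C@H](OC(C)=O)C/C=C(\C)COCc2ccc(OC)cc2)[C@H]1[C@@H](O)C/C(C)=C/COCc1ccc(OC)cc1 | intermediate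
29 | C14 formate, inverted | c1ccccc1SCC1C(=O)O[C@H]([C@@H]2O[C@@]2(C)[C@H](OC(C)=O)C/C=C(\C)COCc2ccc(OC)cc2)[C@H]1[C@H](OC=O)C/C(C)=C/COCc1ccc(OC)cc1 | intermediate
30 | C14-OH (target configuration) | c1ccccc1SCC1C(=O)O[C@H]([C@@H]2O[C@@]2(C)[C@H](OC(C)=O)C/C=C(\C)COCc2ccc(OC)cc2)[C@H]1[C@H](O)C/C(C)=C/COCc1ccc(OC)cc1 | intermediate
31 | C14-OTES | c1ccccc1SCC1C(=O)O[C@H]([C@@H]2O[C@@]2(C)[C@H](OC(C)=O)C/C=C(\C)COCc2ccc(OC)cc2)[C@H]1[C@H](O[Si](CC)(CC)CC)C/C(C)=C/COCc1ccc(OC)cc1 | intermediate
32 | C9,C10-diol | c1ccccc1SCC1C(=O)O[C@H]([C@@H]2O[C@@]2(C)[C@H](OC(C)=O)C/C=C(\C)CO)[C@H]1[C@H](O[Si](CC)(CC)CC)C/C(C)=C/CO | intermediate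
33 | C9,C10-dibromide | c1ccccc1SCC1C(=O)O[C@H]([C@@H]2O[C@@]2(C)[C@H](OC(C)=O)C/C=C(\C)CBr)[C@H]1[C@H](O[Si](CC)(CC)CC)C/C(C)=C/CBr | intermediate
34 | masked macrocycle | c1ccccc1SCC1C(=O)O[C@H]2[C@H]1[C@H](O[Si](CC)(CC)CC)C/C(C)=C/CC/C(C)=C/C[C@@H](OC(C)=O)[C@]1(C)O[C@@H]21 | intermediate
35 | sulfoxide of 34 | c1ccccc1S(=O)CC1C(=O)O[C@H]2[C@H]1[C@H](O[Si](CC)(CC)CC)C/C(C)=C/CC/C(C)=C/C[C@@H](OC(C)=O)[C@]1(C)O[C@@H]21 | intermediate
36 | TES-protected α-methylene lactone | C=C1C(=O)O[C@H]2[C@H]1[C@H](O[Si](CC)(CC)CC)C/C(C)=C/CC/C(C)=C/C[C@@H](OC(C)=O)[C@]1(C)O[C@@H]21 | intermediate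
37 | michaolide F (1R,2S,3S,4S,5R,14R in cembranoid numbering) | C=C1C(=O)O[C@H]2[C@H]1[C@H](O)C/C(C)=C/CC/C(C)=C/C[C@@H](OC(C)=O)[C@]1(C)O[C@@H]21 | target

## Totals and risks

Total steps: 32. Longest linear sequence: 27 (steps 1–9, 12–18, 22–32).

Three steps most likely to fail:
1. **Step 29 (Ni macrocyclisation).** Regiochemistry (C9–C10 versus SN2′), alkene scrambling, and compatibility with the epoxide and sulfide are all unproven. Fallback: convert C9-Br to the allylic phenyl sulfone and C10-OH to the methyl carbonate, then use a Trost-type Pd-catalysed macrocyclic allylic alkylation followed by reductive desulfonylation.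
2. **Step 22 (Barbier), together with the Mitsunobu inversion in steps 24–25.** The diastereoselectivity and the stability of the butenolide bromide are uncertain, and formate cleavage next to the acetate is delicate. Fallback: replace the allylation with conjugate addition of a lithiated 1,3-dithiane of aldehyde 26 to the plain 5-substituted butenolide, trap with Eschenmoser's salt, then unmask the ketone and reduce it at C14.
3. **Step 9 (kinetic resolution for C2).** It loses at least 50% of material and depends on matched/mismatched discrimination by the tartrate. Fallback: oxidise 10 to the divinyl ketone and use Noyori-type asymmetric transfer hydrogenation, or resolve by lipase acylation.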